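In a one-step world, substrate and reagent give mono adduct and nothing else, and the noon run of this same flask already shows how fast that step goes.

| setting | noon | flask |
|---|---|---|
| substrate | 0.050 M | 0.050 M |
| reagent | 2.5 equiv | 2.50 equiv |
| remark | the very flask that is asked about, followed so far |  |
| time |  | 8.0 min |

- noon (time / s: substrate / %, mono adduct / %): 10.0: 94, 6; 25.0: 86, 11; 40.0: 80, 12; 60.0: 71, 17; 90.0: 62, 19

(readings scatter by 1.5 percentage points)



* amount of substrate at 8.0 min, in percent of the substrate charged
* amount of mono adduct at 8.0 min, in percent of the substrate charged
* amount of bis adduct at 8.0 min, in percent of the substrate charged
* amount of triple product at 8.0 min, in percent of the substrate charged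

With reagent held as charged the step is pseudo-first-order, and the last noon reading, 62% of substrate at 90.0 s, gives for its constant a reading of 0.319 min⁻¹. This flask would then hold 7.79% of substrate at 8.0 min. Letting the reagent fall by one for each substrate consumed, from 2.50 equiv, the integrated second-order law lifts substrate to 14.2%, and the constant sinks to 0.209 min⁻¹ by that time.

The readings also demand a further process, since 19 percentage points of the charge is neither substrate nor mono adduct at 90.0 s, while mono adduct averaged 12.9% over that time. Dividing the gap by this average and by the time gives the loss constant of mono adduct, the fraction of it passing on per minute: a reading of 0.983 min⁻¹, with the scatter of its data. Its half-life of 0.705 min is shorter than the 2.17 min of substrate, so in this reckoning mono adduct is taken at a quasi-steady state that falls along with substrate, not one where making and loss are equal, with [mono adduct]/[substrate] equal to the substrate constant over the loss constant minus the substrate constant. At 8.0 min this ratio is 0.271, which puts mono adduct at 3.85%. That leaves 82.0% of the charge, which readings without bis adduct or triple product do not divide.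

The forecast, higher than this reckoning on substrate and mono adduct, gives 21% of substrate, 10% of mono adduct, 55% of bis adduct and 14% of triple product, assuming “a moderately slow third step”.

The flask gives 12.8% of substrate, 3.89% of mono adduct, 13.6% of bis adduct and 0.297% of triple product.

    substrate + reagent → mono adduct + released group (k = 2.70 L mol⁻¹ min⁻¹)
    reagent + mono adduct → bis adduct + released group (k = 1.80 L mol⁻¹ min⁻¹)
    reagent + bis adduct → triple product + released group (k = 0.0510 L mol⁻¹ min⁻¹)
    mono adduct → side product A (k = 0.760 min⁻¹)
    substrate + mono adduct → side product B (k = 2.10 L mol⁻¹ min⁻¹)

In this flask side product A stands at 61.9% at 8.00 min, more than the bis adduct. The passage of mono adduct to bis adduct, with reagent as charged, has a half-life of 3.1 min, and ln(2) over that half-life is about a quarter of the loss constant read from the noon run.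

For the neighbour flask with 0.013 M of substrate, the equivalents and the time being held, this reckoning scales the substrate constant with the charge and keeps the loss constant as read, which gives 55.1% of substrate and 4.10% of mono adduct. The neighbour flask itself gives 52.8% of substrate and 5.11% of mono adduct.

All runs were computed on assumed constants; the scatter is artificial.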